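**Retrosynthetic overview**

1. Oxolane locants: O1, C2 (3,4-dimethoxyphenyl), C3 (CH2OH), C4 (aroyl), C5 (CH2). The target comes from desilylation and C4 epimerisation of an all-cis oxolane, itself made by face-selective hydrogenation of a 4-aroyl-2,5-dihydrofuran whose only stereocentre is C2.
2. Key disconnection: the aryl–carbonyl bond, formed together with the carbonyl–C4 and O1–C5 bonds in a three-component union of an acyclic 2,3-allenol, CO and 5-iodo-1,2,3-trimethoxybenzene under zerovalent palladium.
3. Enabling feature: the ketone carbon sits on C4, between the O-bearing methylene C5 and C3. The array O1–C5–C4(C=O)=C3 is what results when an oxygen adds to the terminal carbon and an acyl group to the central carbon of a 1,2-diene C5=C4=C3.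
4. The allenol comes from 3,4-dimethoxybenzaldehyde and a propargylic pinacol boronate by chiral phosphoric acid-catalysed allenylboration, which sets C2. C2 then relays to C3 (hydrogenation) and C4 (equilibration).
5. Ring order: the oxolane is the only ring formed, in step 3.

Key step: step 3

Remark: the target locants above are used for all intermediates; it is assumed that (R)-TRIP delivers the (S)-carbinol, as in the related allylborations, and the antipodal acid would be used if the sense proves opposite.

**Route**

Step 1
Reactants: 1 tert-butyldimethyl(prop-2-yn-1-yloxy)silane; 2 2-(iodomethyl)-4,4,5,5-tetramethyl-1,3,2-dioxaborolane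
Product: 5 2-[4-(tert-butyldimethylsilyloxy)but-2-yn-1-yl]-4,4,5,5-tetramethyl-1,3,2-dioxaborolane, via lithium acetylide 3 (not isolated), via lithium alkynyl(iodomethyl)borate 4 (not isolated)
Conditions: n-BuLi (1.05 equiv), THF, −78 °C; then 2, −78 °C to rt
Reagents that add atoms: none
Why: The lithium acetylide adds to boron of 2 and the resulting borate undergoes a Matteson-type 1,2-metallate shift of the alkynyl group with loss of iodide, a known entry to propargylic pinacol boronates; no stereocentre is formed.

Step 2
Reactants: 5 2-[4-(tert-butyldimethylsilyloxy)but-2-yn-1-yl]-4,4,5,5-tetramethyl-1,3,2-dioxaborolane; 6 3,4-dimethoxybenzaldehyde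
Product: 8 (1S)-2-({[tert-butyl(dimethyl)silyl]oxy}methyl)-1-(3,4-dimethoxyphenyl)buta-2,3-dien-1-ol, via pinacol borate ester 7 (not isolated)
Conditions: (R)-TRIP (3,3′-bis(2,4,6-triisopropylphenyl)-1,1′-binaphthyl-2,2′-diyl hydrogen phosphate, 10 mol %), 4 Å MS, toluene, 0 °C to rt; aq. NaHCO3 work-up
Reagents that add atoms: none
Why: Chiral Brønsted acid-catalysed asymmetric propargylboration of an aldehyde (SE2′ allenylation) through a closed six-membered transition state should form the C–C bond at the alkyne carbon bearing CH2OTBS, giving the 2-substituted 2,3-allenol regiospecifically, with the acid selecting the aldehyde face to set the (S)-carbinol centre (C2).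

Step 3
Reactants: 8 (1S)-2-({[tert-butyl(dimethyl)silyl]oxy}methyl)-1-(3,4-dimethoxyphenyl)buta-2,3-dien-1-ol; 9 5-iodo-1,2,3-trimethoxybenzene
Product: 10 [(5S)-4-({[tert-butyl(dimethyl)silyl]oxy}methyl)-5-(3,4-dimethoxyphenyl)-2,5-dihydrofuran-3-yl](3,4,5-trimethoxyphenyl)methanone
Conditions: Pd(PPh3)4 (5 mol %), CO (1 atm), K2CO3 (2 equiv), MeCN, 50 °C
Reagents that add atoms: carbon monoxide, [C-]#[O+]
Why: Proposed new method: oxidative addition of zerovalent palladium to the C–I bond of 9 and CO insertion give the aroylpalladium iodide (this insertion makes the aryl–carbonyl bond), which adds across the terminal C4=C5 bond of the allene with the aroyl group on the central carbon C4; the C2 alkoxide then closes onto C5 of the resulting 2-aroyl-π-allyl complex (equivalently, anti-oxypalladation at C5 followed by acyl–vinyl reductive elimination), releasing 10 and zerovalent palladium. The closest known reaction types are the palladium-catalysed carbonylation–coupling–cyclization of allenes bearing tethered N- or O-nucleophiles with aryl iodides and CO, the coupling–cyclization of 2,3-allenols with organic halides to 3-substituted 2,5-dihydrofurans, and the aroylative cyclization of 2-alkynylphenols with aryl iodides and CO; the untested element is the combination with CO on a 2,3-allenol in the endo mode. The oxolane ring closes 5-endo-trig at the distal allene double bond (O1–C5 bond). No stereocentre is created; the C2 carbinol centre takes part in no bond change and is carried into 10, where it later controls C3 and C4. The step needs CO insertion to precede allene capture (CO atmosphere, fast migration of the electron-rich aryl group), O–C5 rather than O–C3 closure (C3 is a fully substituted allyl terminus carrying CH2OTBS while C5 is an unhindered CH2, so the dihydrofuran should be favoured over a vinyloxirane), and a single nucleophile (the primary hydroxyl is silylated, so only the benzylic OH can cyclize).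

Step 4
Reactants: 10 [(5S)-4-({[tert-butyl(dimethyl)silyl]oxy}methyl)-5-(3,4-dimethoxyphenyl)-2,5-dihydrofuran-3-yl](3,4,5-trimethoxyphenyl)methanone
Product: 11 [(3R,4R,5R)-4-({[tert-butyl(dimethyl)silyl]oxy}methyl)-5-(3,4-dimethoxyphenyl)oxolan-3-yl](3,4,5-trimethoxyphenyl)methanone (aryl, CH2OTBS and aroyl all cis)
Conditions: H2 (1 atm), 10% Pd/C, EtOAc, rt
Reagents that add atoms: none
Why: Heterogeneous catalytic hydrogenation of the cyclic enone should deliver H2 syn to the ring face opposite the C2 aryl group, placing H on C3 and C4 anti to the aryl, so that C3 is fixed with CH2OTBS cis to the aryl (the required 2,3-cis relation) and C4 is set provisionally with the aroyl group also cis.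

Step 5
Reactants: 11 [(3R,4R,5R)-4-({[tert-butyl(dimethyl)silyl]oxy}methyl)-5-(3,4-dimethoxyphenyl)oxolan-3-yl](3,4,5-trimethoxyphenyl)methanone
Product: 12 [(3S,4R,5R)-4-({[tert-butyl(dimethyl)silyl]oxy}methyl)-5-(3,4-dimethoxyphenyl)oxolan-3-yl](3,4,5-trimethoxyphenyl)methanone (aroyl trans to CH2OTBS and to aryl)
Conditions: DBU (0.3 equiv), CH2Cl2, rt
Reagents that add atoms: none
Why: Base-mediated epimerisation through the ketone enolate should equilibrate C4, the only acidic stereocentre, to the thermodynamically preferred isomer with the aroyl group trans to the neighbouring CH2OTBS; with the primary oxygen still silylated, a transient retro-oxa-Michael opening can only reclose to the same oxolane.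

Step 6
Reactants: 12 [(3S,4R,5R)-4-({[tert-butyl(dimethyl)silyl]oxy}methyl)-5-(3,4-dimethoxyphenyl)oxolan-3-yl](3,4,5-trimethoxyphenyl)methanone
Product: 13 [(3S,4R,5R)-5-(3,4-dimethoxyphenyl)-4-(hydroxymethyl)oxolan-3-yl](3,4,5-trimethoxyphenyl)methanone (CNP0271206.1)
Conditions: HF·pyridine, pyridine, THF, 0 °C to rt
Reagents that add atoms: none
Why: Fluoride-mediated silyl ether cleavage under buffered, near-neutral conditions should leave the acid-sensitive electron-rich benzylic ether and the base-sensitive β-alkoxy ketone untouched, and no stereocentre is affected.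

**Compound list**

1 | tert-butyldimethyl(prop-2-yn-1-yloxy)silane | C#CCO[Si](C)(C)C(C)(C)C | starting material
2 | 2-(iodomethyl)-4,4,5,5-tetramethyl-1,3,2-dioxaborolane | ICB1OC(C)(C)C(C)(C)O1 | starting material
3 | [3-(tert-butyldimethylsilyloxy)prop-1-yn-1-yl]lithium | [Li]C#CCO[Si](C)(C)C(C)(C)C | intermediate
4 | lithium [3-(tert-butyldimethylsilyloxy)prop-1-yn-1-yl](iodomethyl)(pinacolato)borate | [Li+].CC1(C)O[B-](CI)(C#CCO[Si](C)(C)C(C)(C)C)OC1(C)C | intermediate
5 | 2-[4-(tert-butyldimethylsilyloxy)but-2-yn-1-yl]-4,4,5,5-tetramethyl-1,3,2-dioxaborolane | CC1(C)OB(CC#CCO[Si](C)(C)C(C)(C)C)OC1(C)C | intermediate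
6 | 3,4-dimethoxybenzaldehyde | COc1ccc(C=O)cc1OC | starting material
7 | 2-{[(1S)-2-({[tert-butyl(dimethyl)silyl]oxy}methyl)-1-(3,4-dimethoxyphenyl)buta-2,3-dien-1-yl]oxy}-4,4,5,5-tetramethyl-1,3,2-dioxaborolane | COc1ccc([C@H](OB2OC(C)(C)C(C)(C)O2)C(CO[Si](C)(C)C(C)(C)C)=C=C)cc1OC | intermediate
8 | (1S)-2-({[tert-butyl(dimethyl)silyl]oxy}methyl)-1-(3,4-dimethoxyphenyl)buta-2,3-dien-1-ol | COc1ccc([C@H](O)C(CO[Si](C)(C)C(C)(C)C)=C=C)cc1OC | intermediate
9 | 5-iodo-1,2,3-trimethoxybenzene | COc1cc(I)cc(OC)c1OC | starting material
10 | [(5S)-4-({[tert-butyl(dimethyl)silyl]oxy}methyl)-5-(3,4-dimethoxyphenyl)-2,5-dihydrofuran-3-yl](3,4,5-trimethoxyphenyl)methanone | COc1ccc([C@@H]2OCC(C(=O)c3cc(OC)c(OC)c(OC)c3)=C2CO[Si](C)(C)C(C)(C)C)cc1OC | intermediate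
11 | [(3R,4R,5R)-4-({[tert-butyl(dimethyl)silyl]oxy}methyl)-5-(3,4-dimethoxyphenyl)oxolan-3-yl](3,4,5-trimethoxyphenyl)methanone | COc1ccc([C@@H]2OC[C@H](C(=O)c3cc(OC)c(OC)c(OC)c3)[C@@H]2CO[Si](C)(C)C(C)(C)C)cc1OC | intermediate
12 | [(3S,4R,5R)-4-({[tert-butyl(dimethyl)silyl]oxy}methyl)-5-(3,4-dimethoxyphenyl)oxolan-3-yl](3,4,5-trimethoxyphenyl)methanone | COc1ccc([C@@H]2OC[C@@H](C(=O)c3cc(OC)c(OC)c(OC)c3)[C@@H]2CO[Si](C)(C)C(C)(C)C)cc1OC | intermediate
13 | [(3S,4R,5R)-5-(3,4-dimethoxyphenyl)-4-(hydroxymethyl)oxolan-3-yl](3,4,5-trimethoxyphenyl)methanone | COc1ccc([C@@H]2OC[C@@H](C(=O)c3cc(OC)c(OC)c(OC)c3)[C@@H]2CO)cc1OC | target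

**Step count and risks**

Total step count: 6. Longest linear sequence: 6 steps (1 → 5 → 8 → 10 → 11 → 12 → 13).

Steps most likely to fail:

Step 3 (proposed new method). The aroylpalladium species may be intercepted by the hydroxyl group (ester formation), or arylation may occur without CO uptake. The π-allyl intermediate may close at C3 to a vinyloxirane or lose a β-hydride. The carbonate base may cause vinylogous enolisation at C2 of the product and erode enantiopurity. The fallback uses known chemistry and sets out from 8. Electrophilic iodocyclisation (N-iodosuccinimide, CH2Cl2, 0 °C) is expected to give, by the same 5-endo O1–C5 closure, tert-butyl{[(2S)-2-(3,4-dimethoxyphenyl)-4-iodo-2,5-dihydrofuran-3-yl]methoxy}dimethylsilane F1. Carbonylative Suzuki–Miyaura coupling of this vinyl iodide with commercial (3,4,5-trimethoxyphenyl)boronic acid (COc1cc(B(O)O)cc(OC)c1OC; PdCl2(dppf), CO 1 atm, K2CO3, anisole, 80 °C) then forms the aryl–carbonyl bond by acyl–aryl reductive elimination and comes back to the route at 10.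

Step 4. The doubly activated (benzylic and allylic) C2–O1 bond may undergo hydrogenolytic opening. Palladium hydride may move the double bond out of conjugation, with loss of the C2 stereochemical information. Uptake at the tetrasubstituted alkene may be slow, and the aryl ketone may be over-reduced. The fallback sets out from 10 and replaces hydrogenation by conjugate hydride addition: (IPr)CuCl (IPr = 1,3-bis(2,6-diisopropylphenyl)imidazol-2-ylidene), NaOtBu (cat.), polymethylhydrosiloxane, t-BuOH, toluene, rt. Hydride should add to C3 anti to the C2 aryl group and the copper enolate should be protonated at C4. This would give 11, possibly admixed with 12, and the route is rejoined at 11 before the equilibration of step 5. No new compound arises on this path (entry F0).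

Step 2. Addition of the γ-substituted propargylic pinacol boronate to the electron-rich aldehyde may be sluggish, so that uncatalysed background reaction and weak facial discrimination lower the enantiomeric purity. The fallback sets out from 1 (through its lithium acetylide 3) and from 6, and changes to organochromium chemistry. The acetylide 3 is trapped with paraformaldehyde (THF, −78 °C to rt) to give 4-{[tert-butyl(dimethyl)silyl]oxy}but-2-yn-1-ol F2. Appel bromination (CBr4, PPh3, CH2Cl2, 0 °C) gives [(4-bromobut-2-yn-1-yl)oxy](tert-butyl)dimethylsilane F3. Catalytic asymmetric Nozaki–Hiyama–Kishi allenylation of 6 with this bromide follows: CrCl2 (10 mol %), chiral 1,8-bis(4-isopropyl-4,5-dihydrooxazol-2-yl)-3,6-di-tert-butylcarbazole (antipode chosen for the S alcohol), Mn powder, Me3SiCl, iPr2NEt, THF, rt. It should give, by SE2′ addition of the propargylchromium species, [(1S)-2-({[tert-butyl(dimethyl)silyl]oxy}methyl)-1-(3,4-dimethoxyphenyl)buta-2,3-dien-1-yl]oxy(trimethyl)silane F4. Mild methanolysis of this silyl ether (K2CO3, MeOH, 0 °C) returns to the route at 8.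

Further compounds
F1 | step 3 | tert-butyl{[(2S)-2-(3,4-dimethoxyphenyl)-4-iodo-2,5-dihydrofuran-3-yl]methoxy}dimethylsilane | COc1ccc([C@@H]2OCC(I)=C2CO[Si](C)(C)C(C)(C)C)cc1OC
F0 | step 4 | none | none
F2 | step 2 | 4-{[tert-butyl(dimethyl)silyl]oxy}but-2-yn-1-ol | OCC#CCO[Si](C)(C)C(C)(C)C
F3 | step 2 | [(4-bromobut-2-yn-1-yl)oxy](tert-butyl)dimethylsilane | BrCC#CCO[Si](C)(C)C(C)(C)C
F4 | step 2 | [(1S)-2-({[tert-butyl(dimethyl)silyl]oxy}methyl)-1-(3,4-dimethoxyphenyl)buta-2,3-dien-1-yl]oxy(trimethyl)silane | COc1ccc([C@H](O[Si](C)(C)C)C(CO[Si](C)(C)C(C)(C)C)=C=C)cc1OC
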